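All runs come from a simulation with constants of no real substance, noise included.

A J that has already reacted cannot take any E down with it, and that is where I start on your question.

| setting | south | dawn | summer | dusk | noon |
|---|---|---|---|---|---|
| J | 0.80 M | 0.80 M | 0.80 M | 0.80 M | 0.80 M |
| Q | 0.80 M | 1.60 M | 1.60 M | 1.60 M | 1.60 M |
| temperature | 50 °C | 50 °C | −10 °C | 80 °C | 20 °C |
| remark | run made earlier |  |  |  |  |
| time |  | 20 min | 20 min | 20 min | 20 min |

south run (percent of the J charged)

| time / min | E / % | J / % |
|---|---|---|
| 0.833 | 13.5 | 82.6 |
| 1.50 | 20.8 | 71.1 |
| 2.50 | 25.2 | 58.4 |
| 3.00 | 25.4 | 53.1 |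
| 4.00 | 28.1 | 44.4 |
| 5.00 | 28.8 | 36.4 |
| 6.00 | 27.8 | 31.8 |

(each reading ± 0.5 percentage points)

1. the flask that comes out highest in amount of E, in percent of the J charged, or "all alike" when all lie within 1.5 percentage points (dawn / summer / dusk / noon / all alike)
2. E at the end, in percent of the J charged, dawn
3. E at the end, in percent of the J charged, summer
4. E at the end, in percent of the J charged, dusk
5. E at the end, in percent of the J charged, noon

- the earlier runs were read with a standard deviation of 0.5 percentage points
- the earlier runs do not show what temperature does; that part of a forecast is a guess

In south, J and E together fall short of the charge, and I read that shortfall as E destroyed by J. I take it that each E lost carries one J with it, so I divide the pace of the shortfall by twice the product of E and J, each as a fraction of the J charged. That gives 0.304 min⁻¹ around 2.50 min and 0.308 min⁻¹ around 5.00 min, and the two readings agree. This share of E removed per minute by J at full charge is what I call the bite. At 50 °C, multiplied by J's remaining fraction, it is E's pseudo-first-order loss constant, and ln(2) over that product is E's half-life at that moment.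

Dawn has more Q, so I let J fall at least at south's pace, which leaves about 2.19 % at the end. E's half-life at dawn's end is then 103 min, far longer than the 20 min of the run, so I expect E to stall there. I assume that Q speeds the making of E and leaves the bite unchanged, so I expect dawn's E between south's highest reading of 28.8 % and twice that, and I commit to the middle, 43.2 %. South shows nothing about temperature, so for summer, dusk and noon I commit to no number.

The forecast you brought says dawn 3 %, summer 8 %, dusk 0.2 % and noon 32 %, with noon highest; for dawn its ground is that “20 min is far past the maximum”. On dawn my number differs from it.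

The flasks give dawn 42.7 %, summer 25.5 %, dusk 31.6 % and noon 53.6 %, with noon highest.

    J + Q → E, rate k1*[J]^1.5*[Q] (k = 0.00564 M⁻¹·⁵ s⁻¹, Ea = 39.0 kJ mol⁻¹)
    J + E → L (k = 0.00569 M⁻¹ s⁻¹, Ea = 54.0 kJ mol⁻¹)
    (constants at 50 °C)

In dawn, J stands at 1.07 % after 20.0 min, so the bite gives E a half-life of 210 min, and E moves from 42.7 % to 42.0 % by 200 min. Scaled with the second step's activation energy, the bite in dusk is 1.70 min⁻¹. With J at 0.0730 % after 10.0 min, that gives a half-life of 559 min, and dusk's E reads the same at 20.0 min and 200 min. Dusk's loss came earlier, while J lasted, through the step from J and E to L: without that step, dusk ends at 99.0 % E.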